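If I had material for one more run, I had to choose between charging more reagent and speeding up the transfer.

    target ⇌ isomer of the product (K1 = 1.16, k1 = 1.18 /s)
    starting material + reagent in the reaction phase → target (k2 = 13.3 /M/s)
    2 starting material → homo dimer (k3 = 0.170 /M/s)
    reagent in the reaction phase ⇌ reagent in the second phase, rate k4*([reagent in the reaction phase] - [reagent in the second phase]/K4) per volume of the first phase (K4 = 2.0, k4 = 0.753 /s)
    reagent in the reaction phase + target → over-reacted product (k5 = 9.42 /M/s)

starting material 0.25 M; reagent in the second phase 0.325 M; time 3.0 s; volume of the second phase over the first 2.0

- in percentages every species weighs as the starting material in it: one homo dimer counts as two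
- two of one species on the left: rate k times its square, two consumed each time
- in the second phase: reagent in the second phase; everything else is in the first
- charges count per volume of the first phase; a concentration in a rate is the amount of a species over the volume of its own phase; every rate counts per litre of the first phase
- run time (flask): 3.0 s

- zeta: doubling the amount of reagent in the second phase, all else as stated
- delta: doubling the transfer coefficient of step 4, all else as stated

1. target at 3.0 s, in percent of the starting material charged
2. the change that raises the amount of target at 3.0 s, in percent of the starting material charged most ("none" if none brings more than 2 percentage points) (zeta / delta / none)
3. amount of target at 3.0 s, in percent of the starting material charged, after delta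

I counted turnovers. The number of turnovers of the second phase in the run, N, is the transfer coefficient times the time, over the partition ratio times the volume ratio, and I got 0.565. Reagent in the reaction phase is consumed at a first-order rate of 3.33 /s at the charged starting material, faster than the 0.753 /s of transfer. I therefore took it as a quasi-steady state at 0.0150 M, with transfer running at a fraction φ = 0.815 of its full drive.

The second phase then delivers its charge times one minus exp(−φN). Taking off the standing level left 0.105 M in products. Target and isomer relax in 0.455 s, short against 3.0 s, but target is still being fed and isomer is made from it, so I gave target the equilibrium fraction 1/(1+K) of the pair, with K = 1.16, as a rough estimate on the low side. Each over-reaction costs two reagent units, and the average pair has seen half of the run. These factors cancel, so the pair survives at 0.822.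

That gave target 16.0%. Doubling the transfer coefficient lowers φ to 0.688 and raises the level to 0.0253 M, giving 20.0%. Doubling the charge keeps N and φ, doubles the delivery and squares the survival. I chose zeta.

The forecast gave 17.5%, 21.5% after delta and zeta as best, figures apart from mine but the same choice, holding that “Doubling the reagent charge sustains the feed better than doubling the transfer coefficient”. The flask gave 17.2%, 21.2% after delta and zeta as best, with gains of 6.8 percentage points for zeta and 4.1 points for delta.

At 1.26 s, target went to isomer 8.8 times as fast, by the forward rate, as to over-reacted product, and that forward half-life of 0.59 s is short against 3.0 s. At 3.00 s the flask held target at 17.2% beside isomer at 15.6%, and exp(−φN) had predicted 63.1% of the reagent left in the second phase against 64.0% found. For the same flask read at 1.2 s, N is 0.226, which leaves 83.2% there; that earlier reading held 82.7%.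

The numbers of this flask are invented; the run is a simulation.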